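The ε-ring (carotenoid numbering: C1 gem-dimethyl carbon, C4=C5 alkene with the methyl on C5, C6 stereocentre) is traced back to a cyclohexenone. Its C4=C5 alkene beside the C6–H stereocentre is the reductive-transposition retron of a 4-oxo C5=C6 enone, and that enone, whose C6 and C4 are 1,5-related through C1, is a Robinson product. The annulation of ethyl 3-methyl-2-oxobutanoate with ethyl vinyl ketone joins C1–C2 (Michael addition) and C5–C6 (aldol condensation) in one operation from two acyclic ketones. Asymmetric ketone reduction and an allylic-diazene transposition then set C6 by chirality transfer. Two ring sulfones are finally joined to crocetin dialdehyde, using the C2 symmetry.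

Key step: step 1

Remark: crocetin dialdehyde (14) is taken as a purchasable carotenoid building block, and carotenoid numbering (ring C1–C6, first chain carbon C7) is used in the comments.

Step 1
Reactants: 1 ethyl 3-methyl-2-oxobutanoate; 2 pent-1-en-3-one (ethyl vinyl ketone)
Product: 5 ethyl 2,6,6-trimethyl-3-oxocyclohex-1-ene-1-carboxylate, via Michael diketone 3 (not isolated), via aldol ketol 4 (not isolated)
Conditions: conc. H2SO4 (cat.), hydroquinone (trace), toluene, 50 °C (slow addition of 2), then reflux, Dean–Stark
Reagents that add atoms: none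
Why: Acid-catalysed enolisation of 1 is possible only toward the isopropyl carbon, and this enol adds in a Michael fashion to protonated 2, creating the quaternary gem-dimethyl carbon and its bond to the vinyl CH2 (diketone 3); the ethyl ketone of 3 then enolises toward its CH2 and attacks the strongly electrophilic α-keto ester carbonyl (ketol 4), and loss of water gives the tetrasubstituted enone 5. The closest known reaction type is the acid-catalysed Robinson annulation of α-branched aldehydes such as isobutyraldehyde with alkyl vinyl ketones. The ring is closed by a 6-(enolendo)-exo-trig aldol addition. No stereocentre survives in 5, since the methyl-bearing centre of 4 becomes sp2 on dehydration. The step needs regiocontrol of both enolisations and of the aldol closure: 1 has a single α-hydrogen, the quaternary carbon blocks enolisation on that side of 3, and the only other aldol mode would give a strained cyclobutanol that reverts, so one cyclohexenone is expected. Polymerisation of 2 is the competing path and should be held back by slow addition and the radical inhibitor.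

Step 2
Reactants: 5 ethyl 2,6,6-trimethyl-3-oxocyclohex-1-ene-1-carboxylate
Product: 6 ethyl (3R)-3-hydroxy-2,6,6-trimethylcyclohex-1-ene-1-carboxylate
Conditions: (S)-Me-CBS oxazaborolidine (C18H20BNO, 10 mol%), BH3·SMe2, THF/toluene, −30 °C; MeOH quench, aqueous work-up
Reagents that add atoms: none
Why: Corey–Bakshi–Shibata reduction, in which the catalyst–borane complex binds the ketone oxygen anti to the larger, fully substituted alkenyl carbon and delivers hydride to one face, so that the (S)-catalyst should give the (R)-carbinol (as with aryl alkyl ketones), 1,2-selectively and without touching the ester.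

Step 3
Reactants: 6 ethyl (3R)-3-hydroxy-2,6,6-trimethylcyclohex-1-ene-1-carboxylate
Product: 9 ethyl (1S)-2,6,6-trimethylcyclohex-2-ene-1-carboxylate, via sulfonylhydrazine 7 (not isolated), via allylic diazene 8 (not isolated)
Conditions: 2-nitrobenzenesulfonohydrazide (NBSH), PPh3, DEAD, N-methylmorpholine, −30 °C, then 23 °C
Reagents that add atoms: none
Why: Mitsunobu displacement by the sulfonamide nitrogen of NBSH inverts the carbinol carbon (7), loss of 2-nitrobenzenesulfinic acid on warming gives the monoalkyl diazene 8, and its retro-ene loss of N2 (allylic diazene rearrangement) delivers hydrogen suprafacially to the ester-bearing ring carbon, so the alkene moves to C4=C5 and the new C6 stereocentre should be set as (S) by 1,3-chirality transfer from the (R)-carbinol.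

Step 4
Reactants: 9 ethyl (1S)-2,6,6-trimethylcyclohex-2-ene-1-carboxylate
Product: 10 [(1S)-2,6,6-trimethylcyclohex-2-en-1-yl]methanol
Conditions: LiAlH4, Et2O, 0 °C; quench with Na2SO4·10H2O
Reagents that add atoms: none
Why: LiAlH4 reduction of an ester to the primary alcohol, in which hydride addition at 0 °C should outpace enolisation, so the α-stereocentre is expected to be retained.

Step 5
Reactants: 10 [(1S)-2,6,6-trimethylcyclohex-2-en-1-yl]methanol; 11 1-phenyl-1H-tetrazole-5-thiol
Product: 12 1-phenyl-5-({[(1S)-2,6,6-trimethylcyclohex-2-en-1-yl]methyl}sulfanyl)-1H-tetrazole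
Conditions: PPh3, DIAD, THF, 0 °C → rt
Reagents that add atoms: none
Why: Mitsunobu thioetherification of a primary alcohol by the acidic tetrazolethiol, in which the neighbouring stereocentre is not involved.

Step 6
Reactants: 12 1-phenyl-5-({[(1S)-2,6,6-trimethylcyclohex-2-en-1-yl]methyl}sulfanyl)-1H-tetrazole
Product: 13 1-phenyl-5-({[(1S)-2,6,6-trimethylcyclohex-2-en-1-yl]methyl}sulfonyl)-1H-tetrazole
Conditions: (NH4)6Mo7O24·4H2O (10 mol%), 30% aq. H2O2, EtOH, 0 °C → rt
Reagents that add atoms: hydrogen peroxide, OO
Why: Molybdate-catalysed peroxide oxidation should take the sulfide to the sulfone while sparing the trisubstituted ring alkene.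

Step 7
Reactants: 13 1-phenyl-5-({[(1S)-2,6,6-trimethylcyclohex-2-en-1-yl]methyl}sulfonyl)-1H-tetrazole (2.2 equiv); 14 crocetin dialdehyde
Product: 16 (6S,6'S)-ε,ε-carotene, via apo-carotenal 15 (not isolated)
Conditions: KN(SiMe3)2, DME, −78 °C, then 14, −78 °C → rt; aqueous work-up; then I2 (cat.), hexane, daylight, rt
Reagents that add atoms: none
Why: Double Julia–Kocienski olefination, in which each potassiated sulfone adds to an aldehyde terminus and Smiles rearrangement with loss of SO2 and the tetrazololate forms the C7=C8 alkenes, mainly (E) for a β-branched 1-phenyltetrazolyl sulfone with a potassium counter-ion, while the C6 stereocentres stay untouched and iodine-catalysed photoequilibration should convert residual (Z) isomers into the all-(E) polyene.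

Compound list
1 | ethyl 3-methyl-2-oxobutanoate | CCOC(=O)C(=O)C(C)C | starting material
2 | pent-1-en-3-one (ethyl vinyl ketone) | C=CC(=O)CC | starting material
3 | ethyl 3,3-dimethyl-2,6-dioxooctanoate (Michael diketone, not isolated) | CCOC(=O)C(=O)C(C)(C)CCC(=O)CC | intermediate
4 | ethyl 1-hydroxy-2,6,6-trimethyl-3-oxocyclohexane-1-carboxylate (aldol ketol, diastereomer mixture, not isolated) | CCOC(=O)C1(O)C(C)C(=O)CCC1(C)C | intermediate
5 | ethyl 2,6,6-trimethyl-3-oxocyclohex-1-ene-1-carboxylate | CCOC(=O)C1=C(C)C(=O)CCC1(C)C | intermediate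
6 | ethyl (3R)-3-hydroxy-2,6,6-trimethylcyclohex-1-ene-1-carboxylate | CCOC(=O)C1=C(C)[C@H](O)CCC1(C)C | intermediate
7 | ethyl (3S)-2,6,6-trimethyl-3-[1-(2-nitrobenzenesulfonyl)hydrazin-1-yl]cyclohex-1-ene-1-carboxylate (not isolated) | CCOC(=O)C1=C(C)[C@@H](N(N)S(=O)(=O)c2ccccc2[N+](=O)[O-])CCC1(C)C | intermediate
8 | ethyl (3S)-3-diazenyl-2,6,6-trimethylcyclohex-1-ene-1-carboxylate (not isolated) | CCOC(=O)C1=C(C)[C@@H](N=N)CCC1(C)C | intermediate
9 | ethyl (1S)-2,6,6-trimethylcyclohex-2-ene-1-carboxylate (ethyl (S)-α-cyclogeranate) | CC1=CCCC(C)(C)[C@@H]1C(=O)OCC | intermediate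
10 | [(1S)-2,6,6-trimethylcyclohex-2-en-1-yl]methanol ((S)-α-cyclogeraniol) | CC1=CCCC(C)(C)[C@@H]1CO | intermediate
11 | 1-phenyl-1H-tetrazole-5-thiol | Sc1nnnn1-c1ccccc1 | starting material
12 | 1-phenyl-5-({[(1S)-2,6,6-trimethylcyclohex-2-en-1-yl]methyl}sulfanyl)-1H-tetrazole | CC1=CCCC(C)(C)[C@@H]1CSc1nnnn1-c1ccccc1 | intermediate
13 | 1-phenyl-5-({[(1S)-2,6,6-trimethylcyclohex-2-en-1-yl]methyl}sulfonyl)-1H-tetrazole | CC1=CCCC(C)(C)[C@@H]1CS(=O)(=O)c1nnnn1-c1ccccc1 | intermediate
14 | crocetin dialdehyde, (2E,4E,6E,8E,10E,12E,14E)-2,6,11,15-tetramethylhexadeca-2,4,6,8,10,12,14-heptaenedial | O=C/C(C)=C/C=C/C(C)=C/C=C/C=C(C)/C=C/C=C(C)/C=O | starting material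
15 | (6S)-8'-apo-ε-caroten-8'-al, all-E (not isolated) | CC1=CCCC(C)(C)[C@@H]1/C=C/C(C)=C/C=C/C(C)=C/C=C/C=C(C)/C=C/C=C(C)/C=O | intermediate
16 | (6S,6'S)-ε,ε-carotene, all-E | CC1=CCCC(C)(C)[C@@H]1/C=C/C(C)=C/C=C/C(C)=C/C=C/C=C(C)/C=C/C=C(C)/C=C/[C@@H]1C(C)=CCCC1(C)C | target

Total step count: 7
Longest linear sequence: 7 steps (1 → 5 → 6 → 9 → 10 → 12 → 13 → 16; the last step uses two equivalents of 13).

Steps most likely to fail

Step 1. The hindered, ester-conjugated enol of 1 may add too slowly to 2, so that polymerisation of the vinyl ketone or incomplete cyclodehydration takes over. The fallback sets out from 1 and comes back at 5 by separating the two bond formations. Compound 1 is silylated (Me3SiOTf, Et3N, CH2Cl2, 0 °C) to ethyl 3-methyl-2-[(trimethylsilyl)oxy]but-2-enoate F1. A Mukaiyama–Michael addition of this enol silane to 2 (Sc(OTf)3 cat., CH2Cl2, −78 → 0 °C, dilute acid work-up) should give diketone 3, now isolated. A separate aldol cyclodehydration (TsOH, toluene, reflux, Dean–Stark) should close it to 5.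

Step 3. The Mitsunobu displacement at the hindered allylic carbinol may stall, or ionisation of the activated alcohol may erode the chirality transfer. The fallback sets out from 6 and comes back at 9 and replaces the diazene by a metal hydride. Compound 6 is formylated (HCO2H, Ac2O, pyridine, 0 °C) to ethyl (3R)-3-(formyloxy)-2,6,6-trimethylcyclohex-1-ene-1-carboxylate F2. Palladium-catalysed formate hydrogenolysis (Pd(OAc)2, P(n-Bu)3, THF, rt to 50 °C) should ionise it anti to the formate, and after loss of CO2 the palladium hydride should deliver hydrogen from the metal face to the ester-bearing allyl terminus. The hydrogen again ends up on the face opposite to the original C–O bond, which should give 9 with the same (S) configuration.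

Step 7. The second olefination may remain incomplete, the base may degrade the polyene dialdehyde, or the new C7=C8 bonds may form with poor E/Z control. The fallback sets out from 10 and comes back at 16 by the classical C15 + C10 + C15 Wittig assembly. Swern oxidation of 10 ((COCl)2, DMSO, Et3N, −78 °C) should give (1S)-2,6,6-trimethylcyclohex-2-ene-1-carbaldehyde F3. Wittig reaction with 1-(triphenylphosphoranylidene)propan-2-one (toluene, reflux, base-free) should give (E)-4-[(1S)-2,6,6-trimethylcyclohex-2-en-1-yl]but-3-en-2-one F4. Addition of vinylmagnesium bromide (THF, 0 °C) should give (E)-3-methyl-1-[(1S)-2,6,6-trimethylcyclohex-2-en-1-yl]penta-1,4-dien-3-ol F5 as a carbinol epimer mixture. PPh3·HBr (MeOH, rt) should convert it with allylic transposition into [(2E,4E)-3-methyl-5-[(1S)-2,6,6-trimethylcyclohex-2-en-1-yl]penta-2,4-dien-1-yl]triphenylphosphonium bromide F6. A double Wittig reaction of two equivalents of this salt with purchased (2E,4E,6E)-2,7-dimethylocta-2,4,6-trienedial F7 (NaOMe, MeOH/CH2Cl2, 0 °C → rt), followed by thermal equilibration in refluxing heptane, should give 16.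

Further compounds
F1 | step 1 | ethyl 3-methyl-2-[(trimethylsilyl)oxy]but-2-enoate | CCOC(=O)C(O[Si](C)(C)C)=C(C)C
F2 | step 3 | ethyl (3R)-3-(formyloxy)-2,6,6-trimethylcyclohex-1-ene-1-carboxylate | CCOC(=O)C1=C(C)[C@H](OC=O)CCC1(C)C
F3 | step 7 | (1S)-2,6,6-trimethylcyclohex-2-ene-1-carbaldehyde | CC1=CCCC(C)(C)[C@@H]1C=O
F4 | step 7 | (E)-4-[(1S)-2,6,6-trimethylcyclohex-2-en-1-yl]but-3-en-2-one | CC1=CCCC(C)(C)[C@@H]1/C=C/C(C)=O
F5 | step 7 | (E)-3-methyl-1-[(1S)-2,6,6-trimethylcyclohex-2-en-1-yl]penta-1,4-dien-3-ol | CC1=CCCC(C)(C)[C@@H]1/C=C/C(C)(O)C=C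
F6 | step 7 | [(2E,4E)-3-methyl-5-[(1S)-2,6,6-trimethylcyclohex-2-en-1-yl]penta-2,4-dien-1-yl]triphenylphosphonium bromide | CC1=CCCC(C)(C)[C@@H]1/C=C/C(C)=C/C[P+](c1ccccc1)(c1ccccc1)c1ccccc1.[Br-]
F7 | step 7 | (2E,4E,6E)-2,7-dimethylocta-2,4,6-trienedial | O=C/C(C)=C/C=C/C=C(C)/C=O
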